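**Retrosynthetic overview**
- The target is (4R)-7,8-dihydroxy-4-(4-hydroxy-8-methoxynaphthalen-1-yl)-3,4-dihydronaphthalen-1(2H)-one. Its cyclohexanone ring (C1, C2, C3, C4, C4a, C8a) is closed last through bond C4–C4a, and the same event sets C4.
- Enabling feature: C4 is bonded to C1' of the naphthalene, para to the free C4' hydroxyl, so C4 can be unmasked as the exocyclic carbon of a 1,4-naphthoquinone methide. C4a is para to the C7 hydroxyl of the catechol ring and is the only free position ortho to the acyl-bearing C8a.
- C2, C3 and C4 are therefore brought in as a racemic trans-cyclopropane carrying the naphthyl donor and the aroyl acceptor (extra bond C2–C4). A chiral phosphoric acid opens it with strain release and should funnel both enantiomers through the planar quinone methide to the (R)-tetralone.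
- The cyclopropane comes from a chalcone (Corey–Chaykovsky), the chalcone from a Claisen–Schmidt condensation of an allyl-protected 2',3'-dihydroxyacetophenone with an allyl-protected 4-hydroxy-8-methoxy-1-naphthaldehyde. The aldehyde comes from 1,5-dimethoxynaphthalene by formylation and site-selective demethylation.
- Ring order: the naphthalene and catechol rings are bought; the temporary cyclopropane is formed in step 6; the cyclohexanone ring is formed in step 8.

Key step: step 8

Remark: the sense of induction of the chiral phosphoric acid on this new substrate class cannot be assigned in advance; the catalyst enantiomer that leads to the (R)-tetralone would be identified from a first run. Racemic compounds are drawn as one enantiomer.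

**Route**

Step 1
Reactants: 1 1,5-dimethoxynaphthalene
Product: 3 4,8-dimethoxy-1-naphthaldehyde, via iminium chloride 2 (not isolated)
Conditions: POCl3, DMF, 0 to 80 °C; then H2O
Reagents that add atoms: N,N-dimethylformamide, CN(C)C=O; water, O
Why: Vilsmeier–Haack formylation at the α-position para to a methoxy group, where the two para positions of the symmetric substrate are equivalent and the aldehyde formed is deactivated towards a second formylation.

Step 2
Reactants: 3 4,8-dimethoxy-1-naphthaldehyde
Product: 4 4-hydroxy-8-methoxy-1-naphthaldehyde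
Conditions: NaSEt, DMF, 100 °C; then aq HCl
Reagents that add atoms: none
Why: Nucleophilic (SN2) thiolate demethylation should occur at the methoxy group para to the formyl group, whose naphthoxide is a vinylogous carboxylate, whereas the peri methoxy group at C8 is not conjugated to the aldehyde.

Step 3
Reactants: 4 4-hydroxy-8-methoxy-1-naphthaldehyde
Product: 5 4-(allyloxy)-8-methoxy-1-naphthaldehyde
Conditions: allyl bromide, K2CO3, DMF, rt
Reagents that add atoms: allyl bromide, C=CCBr
Why: Williamson etherification of the acidic naphthol gives an ether that is stable to the basic steps 5 and 6 and removable under neutral conditions.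

Step 4
Reactants: 6 2',3'-dihydroxyacetophenone
Product: 7 2',3'-bis(allyloxy)acetophenone
Conditions: allyl bromide, K2CO3, DMF, 60 °C
Reagents that add atoms: allyl bromide, C=CCBr
Why: Williamson etherification of both catechol hydroxyls, with warming to alkylate the hydrogen-bonded hydroxyl next to the ketone.

Step 5
Reactants: 5 4-(allyloxy)-8-methoxy-1-naphthaldehyde; 7 2',3'-bis(allyloxy)acetophenone
Product: 9 (E)-1-[2,3-bis(allyloxy)phenyl]-3-[4-(allyloxy)-8-methoxynaphthalen-1-yl]prop-2-en-1-one, via aldol adduct 8 (not isolated)
Conditions: KOH, EtOH, rt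
Reagents that add atoms: none
Why: Claisen–Schmidt condensation, in which the aldehyde cannot enolize and E1cB dehydration of aldol 8 gives the thermodynamically favoured (E)-enone.

Step 6
Reactants: 9 (E)-1-[2,3-bis(allyloxy)phenyl]-3-[4-(allyloxy)-8-methoxynaphthalen-1-yl]prop-2-en-1-one
Product: 11 racemic trans-[2,3-bis(allyloxy)phenyl]{(1R*,2R*)-2-[4-(allyloxy)-8-methoxynaphthalen-1-yl]cyclopropyl}methanone, via sulfoxonium betaine 10 (not isolated)
Conditions: Me3S(O)I, NaH, DMSO, rt
Reagents that add atoms: trimethylsulfoxonium iodide, C[S+](C)(C)=O.[I-]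
Why: Corey–Chaykovsky cyclopropanation, in which conjugate addition of dimethylsulfoxonium methylide and 3-exo-tet closure of the freely rotating betaine 10 should set the two cyclopropane stereocenters trans; the product is racemic, which is harmless because step 8 erases this stereochemistry.

Step 7
Reactants: 11 racemic trans-[2,3-bis(allyloxy)phenyl]{(1R*,2R*)-2-[4-(allyloxy)-8-methoxynaphthalen-1-yl]cyclopropyl}methanone
Product: 12 racemic trans-(2,3-dihydroxyphenyl)[(1R*,2R*)-2-(4-hydroxy-8-methoxynaphthalen-1-yl)cyclopropyl]methanone
Conditions: Pd(PPh3)4 (5 mol %), morpholine, THF, rt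
Reagents that add atoms: none
Why: Tsuji–Trost deallylation, in which zerovalent palladium ionizes the three aryl allyl ethers to π-allyl complexes that morpholine captures, under neutral conditions that should leave the aryl ketone and the closed cyclopropane untouched (pH 7 work-up, NEt3-deactivated silica, argon).

Step 8
Reactants: 12 racemic trans-(2,3-dihydroxyphenyl)[(1R*,2R*)-2-(4-hydroxy-8-methoxynaphthalen-1-yl)cyclopropyl]methanone
Product: 14 (4R)-7,8-dihydroxy-4-(4-hydroxy-8-methoxynaphthalen-1-yl)-3,4-dihydronaphthalen-1(2H)-one (the target), via naphthoquinone methide 13 (not isolated)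
Conditions: TRIP [3,3'-bis(2,4,6-triisopropylphenyl)-1,1'-binaphthyl-2,2'-diyl hydrogen phosphate] (10 mol %, its enantiomer selected for the 4R product), 4 Å MS, CH2Cl2 (0.005 M), 35 °C
Reagents that add atoms: none
Why: Proposed new method: the phosphoric acid hydrogen-bonds to the aryl ketone and, pushed by the para hydroxyl at C4' and by release of ring strain, the cyclopropane bond between the naphthyl-bearing and the acyl-bearing carbon breaks heterolytically to give, after enol–ketone tautomerism, the planar achiral 1,4-naphthoquinone methide 13, so that both enantiomers (and any cis isomer) of 12 converge on one intermediate. The catechol-ring carbon that is para to the C3 hydroxyl and ortho to the acyl group then adds to the exocyclic methide carbon in a 6-exo-trig Friedel–Crafts closure (bond C4–C4a), and rearomatization of both rings should make this step irreversible. The closest known reaction types are the Lewis-acid cyclization of 2-aryl cyclopropyl aryl ketones to racemic 4-aryl-1-tetralones, the chiral-phosphoric-acid Cloke–Wilson rearrangement of racemic donor–acceptor cyclopropyl ketones (stereoconvergent through the ring-opened cation) and phosphoric-acid-catalysed enantioselective 1,6-Friedel–Crafts additions to para-quinone methides; new is their combination with an arene carbon as the ring-closing nucleophile. C4 is set in the C–C bond-forming step by the chiral phosphate, which is expected to be hydrogen-bonded to the quinone methide oxygen and to the hydroxy ketone of the aroyl unit and so to shield one face of the methide. The step needs C- over O-cyclization and ring closure over intermolecular alkylation of the naphthol ring: O-closure to the dihydrofuran or to the seven-membered aryl ether should be reversible under the acid whereas C–C closure is not, only one position ortho to the acyl group is free, and high dilution disfavours oligomerization.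

**Compound list**
1 | 1,5-dimethoxynaphthalene | COc1cccc2c(OC)cccc12 | starting material
2 | N-[(4,8-dimethoxynaphthalen-1-yl)methylidene]-N-methylmethanaminium chloride | C[N+](C)=Cc1ccc(OC)c2cccc(OC)c12.[Cl-] | intermediate (not isolated)
3 | 4,8-dimethoxy-1-naphthaldehyde | O=Cc1ccc(OC)c2cccc(OC)c12 | intermediate
4 | 4-hydroxy-8-methoxy-1-naphthaldehyde | O=Cc1ccc(O)c2cccc(OC)c12 | intermediate
5 | 4-(allyloxy)-8-methoxy-1-naphthaldehyde | O=Cc1ccc(OCC=C)c2cccc(OC)c12 | intermediate
6 | 2',3'-dihydroxyacetophenone | CC(=O)c1cccc(O)c1O | starting material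
7 | 2',3'-bis(allyloxy)acetophenone | CC(=O)c1cccc(OCC=C)c1OCC=C | intermediate
8 | racemic 1-[2,3-bis(allyloxy)phenyl]-3-hydroxy-3-[4-(allyloxy)-8-methoxynaphthalen-1-yl]propan-1-one (aldol adduct) | O=C(CC(O)c1ccc(OCC=C)c2cccc(OC)c12)c1cccc(OCC=C)c1OCC=C | intermediate (not isolated)
9 | (E)-1-[2,3-bis(allyloxy)phenyl]-3-[4-(allyloxy)-8-methoxynaphthalen-1-yl]prop-2-en-1-one | O=C(/C=C/c1ccc(OCC=C)c2cccc(OC)c12)c1cccc(OCC=C)c1OCC=C | intermediate
10 | sulfoxonium enolate betaine from conjugate addition of the ylide to 9 | C[S+](C)(=O)CC(C=C([O-])c1cccc(OCC=C)c1OCC=C)c1ccc(OCC=C)c2cccc(OC)c12 | intermediate (not isolated)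
11 | racemic trans-[2,3-bis(allyloxy)phenyl]{(1R*,2R*)-2-[4-(allyloxy)-8-methoxynaphthalen-1-yl]cyclopropyl}methanone (one enantiomer drawn) | O=C(c1cccc(OCC=C)c1OCC=C)[C@@H]1C[C@H]1c1ccc(OCC=C)c2cccc(OC)c12 | intermediate
12 | racemic trans-(2,3-dihydroxyphenyl)[(1R*,2R*)-2-(4-hydroxy-8-methoxynaphthalen-1-yl)cyclopropyl]methanone (one enantiomer drawn) | O=C(c1cccc(O)c1O)[C@@H]1C[C@H]1c1ccc(O)c2cccc(OC)c12 | intermediate
13 | 4-[4-(2,3-dihydroxyphenyl)-4-oxobutylidene]-5-methoxynaphthalen-1(4H)-one (naphthoquinone methide) | O=C(CCC=C1C=CC(=O)c2cccc(OC)c12)c1cccc(O)c1O | intermediate (not isolated)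
14 | (4R)-7,8-dihydroxy-4-(4-hydroxy-8-methoxynaphthalen-1-yl)-3,4-dihydronaphthalen-1(2H)-one | COc1cccc2c(O)ccc([C@H]3CCC(=O)c4c3ccc(O)c4O)c12 | target

**Step count**
Total steps: 8. Longest linear sequence: 7 (steps 1, 2, 3, 5, 6, 7, 8).

**Steps most likely to fail**

Step 8 (proposed new method). The facial discrimination in the C–C bond formation on the catalyst-bound quinone methide may be too low, and intermolecular alkylation of the electron-rich naphthol ring may outrun the ring closure. The fallback uses known chemistry, sets out from 11 and comes back at 14. Lewis-acid cyclization of the allyl-protected cyclopropane (SnCl4, CH2Cl2, 0 °C, the known cyclization of 2-aryl cyclopropyl aryl ketones to 4-aryl-1-tetralones) should give racemic 7,8-bis(allyloxy)-4-[4-(allyloxy)-8-methoxynaphthalen-1-yl]-3,4-dihydronaphthalen-1(2H)-one F1. Reagent-controlled CBS reduction with (S)-Me-CBS [(S)-1-methyl-3,3-diphenyltetrahydro-1H,3H-pyrrolo[1,2-c][1,3,2]oxazaborole] and catecholborane (toluene, −40 °C; catecholborane is chosen to spare the allyl alkenes) is expected to convert the two enantiomers into two diastereomers, (1R,4R)-7,8-bis(allyloxy)-4-[4-(allyloxy)-8-methoxynaphthalen-1-yl]-1,2,3,4-tetrahydronaphthalen-1-ol F2 and (1R,4S)-7,8-bis(allyloxy)-4-[4-(allyloxy)-8-methoxynaphthalen-1-yl]-1,2,3,4-tetrahydronaphthalen-1-ol F3. These are separated by chromatography, a resolution known for racemic 4-aryl-1-tetralones. Dess–Martin oxidation of F2 should give (4R)-7,8-bis(allyloxy)-4-[4-(allyloxy)-8-methoxynaphthalen-1-yl]-3,4-dihydronaphthalen-1(2H)-one F4, and deallylation under the conditions of step 7 gives 14.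

Step 7. The liberated naphthoxide may be C-allylated by the π-allyl palladium intermediate, and the push–pull cyclopropane may open on acidic silica once the phenols are free, which would feed racemic material into step 8. The fallback sets out from 11 and comes back at 12. After the deallylation, the crude phenols are acetylated in the same flask (Ac2O, pyridine) to give racemic trans-3-{[(1R*,2R*)-2-(4-acetoxy-8-methoxynaphthalen-1-yl)cyclopropyl]carbonyl}-1,2-phenylene diacetate F5. This compound has no free donor hydroxyl and can be purified and stored. Methanolysis (catalytic K2CO3, MeOH, 0 °C, neutralization with solid NH4Cl, filtration, evaporation) then releases 12 with only a volatile by-product, and 12 is used without chromatography.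

Step 2. Site selectivity may be lost through cleavage of the peri ether as well, and the thiolate may be consumed by the aldehyde. The fallback sets out from 3 and comes back at 5. Exhaustive demethylation (BBr3, CH2Cl2, −78 to 0 °C) should give 4,8-dihydroxy-1-naphthaldehyde F6. Allylation with one equivalent of allyl bromide and KHCO3 in DMF should take place at the more acidic C4 hydroxyl (para to the formyl group) and give 4-(allyloxy)-8-hydroxy-1-naphthaldehyde F7. Methylation of the remaining peri hydroxyl (MeI, K2CO3, acetone) gives 5.

**Further compounds**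
F1 | step 8 | racemic 7,8-bis(allyloxy)-4-[4-(allyloxy)-8-methoxynaphthalen-1-yl]-3,4-dihydronaphthalen-1(2H)-one | COc1cccc2c(OCC=C)ccc(C3CCC(=O)c4c3ccc(OCC=C)c4OCC=C)c12
F2 | step 8 | (1R,4R)-7,8-bis(allyloxy)-4-[4-(allyloxy)-8-methoxynaphthalen-1-yl]-1,2,3,4-tetrahydronaphthalen-1-ol | COc1cccc2c(OCC=C)ccc([C@H]3CC[C@@H](O)c4c3ccc(OCC=C)c4OCC=C)c12
F3 | step 8 | (1R,4S)-7,8-bis(allyloxy)-4-[4-(allyloxy)-8-methoxynaphthalen-1-yl]-1,2,3,4-tetrahydronaphthalen-1-ol | COc1cccc2c(OCC=C)ccc([C@@H]3CC[C@@H](O)c4c3ccc(OCC=C)c4OCC=C)c12
F4 | step 8 | (4R)-7,8-bis(allyloxy)-4-[4-(allyloxy)-8-methoxynaphthalen-1-yl]-3,4-dihydronaphthalen-1(2H)-one | COc1cccc2c(OCC=C)ccc([C@H]3CCC(=O)c4c3ccc(OCC=C)c4OCC=C)c12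
F5 | step 7 | racemic trans-3-{[(1R*,2R*)-2-(4-acetoxy-8-methoxynaphthalen-1-yl)cyclopropyl]carbonyl}-1,2-phenylene diacetate (one enantiomer drawn) | O=C(c1cccc(OC(C)=O)c1OC(C)=O)[C@@H]1C[C@H]1c1ccc(OC(C)=O)c2cccc(OC)c12
F6 | step 2 | 4,8-dihydroxy-1-naphthaldehyde | O=Cc1ccc(O)c2cccc(O)c12
F7 | step 2 | 4-(allyloxy)-8-hydroxy-1-naphthaldehyde | O=Cc1ccc(OCC=C)c2cccc(O)c12
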